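In a closed flask of constant volume, the starting material charged stays conserved: its shares in starting material, target, isomer of the product, over-reaction product and quenched substrate add up to the charge. Theta and alpha differ in their protic impurity, and both are read at 4.0 h.

the same everywhere: starting material 0.10 M

| charge | coupling partner | protic impurity | remark | time |
|---|---|---|---|---|
| north | 2 equiv | 0.029 M | run made earlier |  |
| south-west | 2 equiv | 0.035 M | run made earlier |  |
| theta | 2.00 equiv | 0.0200 M |  | 4.0 h |
| alpha | 2.00 equiv | 0.0260 M |  | 4.0 h |

| run | time / min | isomer of the product / % | over-reaction product / % | starting material / % | target / % |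
|---|---|---|---|---|---|
| north | 10.0 | 3.4 | 0.6 | 68.3 | 6.4 |
| north | 30.0 | 6.9 | 8.3 | 47.6 | 10.1 |
| north | 60.0 | 8.7 | 18.3 | 35.2 | 7.8 |
| north | 80.0 | 9.7 | 23.5 | 29.3 | 6.3 |
| north | 120 | 14.7 | 32.7 | 21.9 | 4.8 |
| south-west | 10.0 | 2.5 | 1.8 | 64.6 | 7.8 |
| south-west | 30.0 | 6.6 | 9.6 | 43.5 | 9.1 |
| south-west | 60.0 | 7.7 | 16.6 | 31.9 | 7.7 |
| south-west | 80.0 | 10.2 | 23.4 | 27.9 | 3.6 |
| south-west | 120 | 14.1 | 31.5 | 19.4 | 5.6 |

(readings scatter by 1 percentage point)

1. which of these there is most of at the end, counted by the starting material in it, theta (isomer of the product / over-reaction product / target / starting material)
2. which of these there is most of at the end, counted by the starting material in it, alpha (isomer of the product / over-reaction product / target / starting material)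
3. how much there is at the end of the one of these that leads, in percent of the starting material charged: theta
4. how much there is at the end of the one of these that leads, in percent of the starting material charged: alpha

- on the list of suspects stand: starting material + coupling partner <-> target; starting material + coupling partner <-> isomer of the product; starting material + protic impurity -> quenched substrate; target -> over-reaction product

The readings seem to break that balance: over their last three readings, the sealed north flask misses 29.0 % of its charge and the south-west flask 33.5 %. Quenched substrate is never read, though, and the impurity charges come to 29.0 % and 35.0 % of the starting material.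

The north flask already misses 21.3 % at 10.0 min, which gives the impurity a time constant near 7.54 min. Its later starting material decays with a time constant of about 126 min, so the time constant of the quench is much shorter. In theta the protic impurity is the limiting reagent of the quench, its charge being smaller than that of starting material, and the same holds in alpha. By my reckoning, theta therefore enters the slow stage with 80.0 % of its charge and alpha with 74.0 %. This is the usable share u, the starting-material charge less the impurity charge, over the starting-material charge.

At 120 min, over-reaction product over u reads 46.1 % in north and 48.5 % in south-west, so my reckoning freezes that share and puts the over-reaction product of theta over that of alpha at 1.08.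

The forecast names over-reaction product for theta and over-reaction product for alpha, at 48 % and 44 %: “Scaling by available material, over-reaction product leads in both runs”.

The flasks give over-reaction product at 48.9 % in theta and over-reaction product at 45.6 % in alpha.

    starting material + coupling partner ⇌ target (K = 4.30 M⁻¹, k = 3.30 M⁻¹ h⁻¹)
    starting material + coupling partner ⇌ isomer of the product (K = 14.0 M⁻¹, k = 1.10 M⁻¹ h⁻¹)
    starting material + protic impurity → quenched substrate (k = 88.0 M⁻¹ h⁻¹)
    target → over-reaction product (k = 2.40 h⁻¹)

Leader over u is 61.1 % in theta and 61.6 % in alpha, and theta holds 20.0 % quenched substrate against 20.0 % from u. A neighbour of theta charged with 0.40 M of starting material has u of 95.0 % and holds 5.00 % quenched substrate against 5.00 % from u. Theta is not at rest at 4.00 h, and the flask holds a reserve that the number there doesn't show. By 40.0 h, quenched substrate still stands at 20.0 %, but isomer of the product falls from 17.9 % to 3.23 %, and over-reaction product gains 27 percentage points to reach 76.0 %.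

The earlier runs and the new flask stem from a simulated flask with constants of no real substance.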